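Percent of the J and D charged together is the unit of every reading here, and in that unit I have to set the next run: J and D as given, and how much solid E beside them.

| flask | J | D | E | remark | time |
|---|---|---|---|---|---|
| zeta | 0.10 M | 0.10 M | 0.80 M | run made earlier |  |
| eta | 0.15 M | 0.15 M | 0.80 M | run made earlier |  |
| gamma | 0.20 M | 0.20 M | 1.6 M | run made earlier |  |
| flask | 0.20 M | 0.20 M | 0.800 M |  | 20 h |

- zeta (time / h: Z / %, G / %): 1.00: 0.1, 1.0; 3.00: 3.4, 2.2; 6.00: 8.9, 0; 8.00: 10.6, 5.1; 12.0: 17.4, 4.5
- eta (time / h: Z / %, G / %): 2.50: 4.4, 3.7; 5.00: 6.1, 2.4; 8.00: 12.4, 3.5; 10.0: 14.3, 3.5; 12.0: 14.6, 4.4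
- gamma (time / h: Z / %, G / %): 1.00: 0.4, 0.3; 3.00: 1.5, 0; 6.00: 6.9, 1.0; 8.00: 9.5, 1.5; 12.0: 13.6, 4.4

(standard deviation of a reading: 1 percentage point)

- Z and G together, in percent of the J and D charged together, at 20 h
- excess of Z over G in the product at 20 h
- whether the exchange between J and D keeps pace with the reaction: how far the product's excess at 20 h gets from its value without exchange to its value with instant exchange (above 80% keeps pace, below 20% hardly takes part, else lags behind)

- Q is single-handed; J and D are mirror images of each other, charged as a racemate, each of them at the stated concentration
- given per volume of solution although it is solid: E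
- at the start none of E is in solution
- an excess is the difference of the two amounts in percent of their sum
- an excess is below zero if the other one leads
- the handed part of Q does not stay in what it makes, so the products of the two hands are mirror images too

At 12.0 h the gamma run, with 1.6 M of E, has made 18.0% of product and the zeta run, with 0.80 M, has made 21.9%. The gamma figure is lower, although these runs differ in J and D as well, so I see no sign of a gain from more E and charge 0.800 M.

What remains is whether I may leave this flask for the full 20 h. If J and D interconvert much faster than either reacts, they stay equal, and Z and G form in a fixed ratio s, the selectivity factor, however long the run. If they do not, J falls ahead of D and a long run lowers the excess. The readings at 12.0 h, summed over the runs, give s = 3.43 as a reading. The balanced excess, s minus one over s plus one, is then 54.8%. The same sum at 8.00 h gives 52.6%, lower than the later figure, but each reading scatters by 1 percentage point, so this pair does not tell a fall from none. As my own judgement, which these readings do not prove, I keep the full time and expect the balanced excess, with the exchange keeping pace.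

The forecast gives 30% of product and an excess of 56%, with the exchange lags behind, since “the noise cannot settle it”. I differ from it on the exchange.

The flask gives 32.5% of product at 20 h with an excess of 51.4%, which is 3.4 points below my 54.8%, and its exchange keeps pace, 99.3% of the way to the instant value.

    Q + D → G (k = 0.00250 M⁻¹ min⁻¹)
    Q + J → Z (k = 0.00780 M⁻¹ min⁻¹)
    Q → L (k = 9.00 × 10⁻⁵ min⁻¹)
    J ⇌ D (k = 0.120 min⁻¹)
    E ⇌ Q, rate k5*(cs5 - [Q]) while solid is left; crystals form when [Q] > cs5 (solubility = 0.0740 M, k = 0.0220 min⁻¹)
    2 Q → X (k = 0.00730 M⁻¹ min⁻¹)

At 20.0 h the rate of J to Z is 0.0043 of the forward rate of J to D, far slower, and the flask holds J at 33.7% and D at 33.8%. The neighbour flask with 1.4 M of E also holds J at 33.7% and D at 33.8%, and against the balanced excess of 54.8% it gives 51.4%.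

The runs were generated by integration with constants of no real substance; the scatter is artificial.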